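**Locants used below.** Core ring C1–C5: C1 carries the side chain, C2 is CH2, C3 carries O-acyl, C4 carries CH3, C5 carries CH2OH (carbon C6). C1′ is the exocyclic methine on C1, C2′ its CH2O-acyl carbon, C3′ its CH2OH carbon. Acyl chain: a1 (C=O) to a6 (CH3), with the formyl group on a4 and the 2-oxoethyl arm on a3. With the ring drawn so that C1→C5 runs clockwise, β points to the viewer and α away.

## Analysis of the target

The target 31 is a tetrasubstituted cyclopentane with C1 (α side chain), C3 (β acyloxy), C4 (α methyl) and C5 (β hydroxymethyl), so every vicinal pair is trans. A fifth core stereocentre, C1′, lies outside the ring and exists only because one of its two CH2O arms is acylated and the other is free. Two identical acyl groups, (3S,4E)-4-formyl-3-(2-oxoethyl)hex-4-enoyl, sit on O-C3 and O-C2′, and each brings one stereocentre (a3) and a trisubstituted E-enal. Sensitive features are the four aldehydes (two of them 1,5-related to an enal), the 1,3-diol monoester at C1′, where acyl migration would scramble C1′, and the two free primary alcohols. The difficulties are three: telling four hydroxyls apart (two acylated, two free), setting C1′ next to the ring, and releasing two dialdehyde units at the very end under near-neutral conditions. The strategy rests on reading C4(CH3)–C5–C6 as a crotonaldehyde unit, C3 as a carbon that can carry two acetyl groups, and C2–C1–C1′–C3′ as an enoate tether. An amine-catalysed Michael/Michael domino then forms C3–C4 and C1–C5 and sets C4, C5 and C1 in one step from achiral materials.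

## Retrosynthetic reasoning

**31 ⇒ 30 ⇒ 29.** In each acyl group the formyl carbon on a4 and the aldehyde carbon of the oxoethyl arm are joined to a cis-1,2-diol on a cyclopentane, so that all four aldehydes of 31 come from one glycol cleavage of hexol 30. The ethylidene group of that ring already holds the enal geometry. Hexol 30 comes from 29 by acid hydrolysis of two acetonides and two primary silyl ethers, so the last two steps need neither base nor oxidant beyond the glycol cleavage.

**29 ⇒ 22 + 28.** Both ester C–O bonds are cut. This leaves one chiral acid, 28, used twice, and a core diol 22 in which only O-C3 and O-C2′ are free. The forward step is a double esterification of a primary and a secondary alcohol with an acid that has no α-stereocentre.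

**28 ⇒ 27 ⇒ 26 ⇒ 24 ⇒ 23.** The ethylidene C=C is cut back to ketone 26 (Wittig ethylidenation). The C–C bond between the ring and the acetate arm is cut back to ketone 24 (enolate alkylation anti to the acetonide, which sets the later a3 centre). Ketone 24 is the hydrogenation product of the purchasable enone 23, whose acetonide supplies both the absolute configuration and the masked diol.

**22 ⇒ 21 ⇒ 20 ⇒ 19.** The two hydroxyls to be acylated are carried as benzyl-type ethers (benzyl on O-C2′, benzyloxymethyl on O-C3) and freed together by hydrogenolysis. The two hydroxyls that stay free in 31 (O-C3′ and O-C6) are silylated in 21. Both arise in 20 from one hydride reduction of δ-lactone 19, whose carbonyl carbon is C3′ and whose ring oxygen sits on C6. The lactone therefore makes the two arms of C1′ chemically different from the start.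

**19 ⇒ 17 ⇒ 15.** The C1′–C2′ bond is cut: benzyloxymethylation of the enolate of the trans-fused lactone 15. The needed epimer has the new group equatorial (trans to C2). Axial entry of the electrophile is expected to give the other epimer 17 first, so the plan sends everything through one enolate and sets C1′ by protonation, where axial entry of the proton and product stability point the same way.

**15 ⇒ 14 ⇒ 12 ⇒ 11.** The C3–O bond is traced to a C3–acetyl bond (Baeyer–Villiger oxidation with retention). The acetate formed is exchanged for an acetal because an acetate would compete for base in the enolate steps.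

**11 ⇒ 9 ⇒ 8.** Lactone 11 comes from 8 by aldehyde reduction (9), retro-Claisen loss of one of the two acetyl groups with equilibration at C3, and lactonisation between O-C6 and the ester on C1′.

**8 ⇒ 5 + 6.** The C3–C4 and C1–C5 bonds are cut. Crotonaldehyde 6 supplies C4 (with its methyl), C5 and C6; the diketone-enoate 5 supplies C3, C2, C1, C1′ and C3′. The forward reaction must set C4 by catalyst control and relay it to C5 and C1. Two acetyl groups are chosen so that C3 is acidic but not stereogenic at this stage.

**5 ⇒ 3 + 4; 3 ⇒ 1 + 2.** The enoate double bond is cut by cross-metathesis to allyl diketone 3 and acrylate 4, and 3 comes from 1 and 2. This route to 5 is preferred to direct enolate alkylation with a 4-halo-enoate because it installs the enoate without base. The enol of 5 can otherwise close onto its own enoate.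

## Alternatives that were turned down

**Alternative 1:** Disconnection of C1–C1′ and the O–C3′ acetal bond of the bicyclic acetal A1 (3-ethoxy-7-methyl-6-(4-methoxybenzyloxy)-4-[(4-methoxybenzyloxy)methyl]-3,4,4a,5,6,7-hexahydrocyclopenta[c]pyran, endo adduct). The forward key step is an inverse-demand hetero-Diels–Alder reaction of cyclopentene carbaldehyde A2 (as a 1-oxadiene) with E-enol ether A3.
- For it: one concerted step forms the pyran and sets C1 and C1′ together, with their relative configuration fixed by enol-ether geometry and the endo rule. The oxygen pattern is also built in: the two hydroxyls to be acylated arrive as 4-methoxybenzyl ethers and the two free ones come out of the acetal and enol ether. On C1′ this is stronger than the chosen route, which needs an enolate alkylation and a separate epimerisation.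
- Against it: A2 is an enal without a second activating group, a weak heterodiene that would need a Lewis acid such as Eu(fod)3 or high pressure. Face selectivity at C1 depends only on the remote C3 and C4 substituents, and C5 is set later by protonation. A2 itself must be made as a single enantiomer with the trans C3/C4 pair in a separate multistep sequence, so the key step creates no absolute configuration.
- Comparison: the chosen domino creates the ring and three ring stereocentres catalytically from achiral components and belongs to a known reaction class for closely related substrates.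

**Alternative 2:** Disconnection of C5–C6 (as a vinyl group) and C4–CH3 of cyclopentanone A4 (trans,trans-4-(2,2-dimethyl-1,3-dioxan-5-yl)-2-methyl-3-vinylcyclopentan-1-one), made from enone A5 by CuI-catalysed vinyl Grignard addition anti to the C1 substituent and methylation of the resulting enolate.
- For it: a well-tried three-component coupling, a very short path to the trans,trans ring, and C3 already carries oxygen, so no retro-Claisen/Baeyer–Villiger detour is needed. On ring step count it is stronger than the chosen route.
- Against it: C1′ sits in a symmetric dioxane, so it is not a stereocentre in A4, and the two diastereotopic CH2O arms must later be told apart with nothing to direct the choice. The C3 ketone must be reduced to the alcohol trans to the adjacent methyl group, which is the direction a hydride reagent avoids. The absolute configuration has to be bought with A5. Enolate methylation after conjugate addition also competes with proton transfer and over-alkylation.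
- Comparison: the chosen route differentiates the two C1′ arms from the outset (lactone carbonyl against benzyloxymethyl) and derives C3–O with retention from a centre set under thermodynamic control.

**Alternative 3:** Disconnection of both a3–a4 bonds of the fully protected bis-adduct A6, made from core bis-enoate A7 and alkenylboronic acid A8 by a twofold conjugate addition under a chiral rhodium catalyst such as [Rh(cod)OH]2 with a chiral bisphosphine.
- For it: the most convergent treatment of the acyl groups. Both a3 centres are set by the catalyst, no chiral acid has to be made, and the enal geometry is carried in A8 from a defined alkenyl halide. On alkene geometry this is stronger than a Wittig reaction.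
- Against it: it leaves the core untouched, since A7 is simply a diester of diol 22. The nucleophile is α-branched and the acceptors are β-alkyl enoate esters, a slow pairing in which protodeboronation competes. Two additions must both be selective on one valuable molecule, one of them at the secondary ester next to ring stereocentres. Unveiling takes three operations on a sensitive compound: desilylation, allylic oxidation beside two free primary alcohols, and acetal hydrolysis.
- Comparison: the chosen route makes the a3 centre once, off the core, from a chiral-pool ketone, and releases all four aldehydes in one neutral glycol cleavage.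

Key step: step 3

Remark on the chemistry (assumption): enone 23, the acetonide of (4R,5R)-4,5-dihydroxycyclopent-2-enone, is taken as a purchased single enantiomer.

## Route

Step 1
Reactants: 1 pentane-2,4-dione (acetylacetone); 2 allyl bromide
Product: 3 3-allylpentane-2,4-dione
Conditions: K2CO3, acetone, reflux (1 in excess)
Reagents that add atoms: none
Why: C-Alkylation of a 1,3-diketone enolate with an allylic bromide (SN2); the excess of 1 keeps the mono-allyl product from reacting again.

Step 2
Reactants: 3 3-allylpentane-2,4-dione; 4 ethyl acrylate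
Product: 5 ethyl (E)-5-acetyl-6-oxohept-2-enoate
Conditions: second-generation Grubbs catalyst RuCl2(=CHPh)(PCy3)(H2IMes) (2 mol %), CH2Cl2, 40 °C
Reagents that add atoms: none
Why: Olefin cross-metathesis of a terminal alkene with an acrylate should give the E-enoate with loss of ethene; no base is present, so the enol of the diketone is not driven into oxa-Michael closure onto the new enoate.

Step 3
Reactants: 5 ethyl (E)-5-acetyl-6-oxohept-2-enoate; 6 (E)-but-2-enal (crotonaldehyde)
Product: 8 ethyl 2-[(1S,2S,3R)-4,4-diacetyl-2-formyl-3-methylcyclopentyl]acetate, via open-chain enamine 7 (not isolated)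
Conditions: (S)-2-[diphenyl(trimethylsilyloxy)methyl]pyrrolidine (20 mol %), PhCO2H (20 mol %), toluene, 0 °C → rt
Reagents that add atoms: none
Why: The amine condenses with 6 to an E-iminium ion, one face of which is blocked by the diphenyl(silyloxy)methyl group. The enol of 5 adds through its central carbon to the β-carbon from the open face (Michael addition, C3–C4 bond), which with the (S)-catalyst should give the R configuration at C4. The resulting enamine 7 attacks the β-carbon of the tethered enoate in a 5-exo-trig Michael closure (C1–C5 bond), and hydrolysis of the ring iminium ion returns the catalyst. The closest known reaction type is the diarylprolinol silyl ether catalysed Michael/Michael domino of enals with enoate-tethered malonates and β-dicarbonyl compounds. C4 is set by the catalyst; C5 and C1 are relayed from C4 in an envelope-like transition state that keeps the methyl group and the enoate chain pseudo-equatorial, so the formyl group ends trans to methyl and the acetate arm trans to formyl. C5 remains epimerisable through the enamine and should settle in the trans,trans arrangement. The step needs C-attack of the diketone, 1,4-addition, and ring closure faster than oxa-Michael closure of 5; the acid co-catalyst keeps the medium non-basic, and after the first addition C3 is quaternary and can no longer enolise.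

Step 4
Reactants: 8 ethyl 2-[(1S,2S,3R)-4,4-diacetyl-2-formyl-3-methylcyclopentyl]acetate
Product: 9 ethyl 2-[(1S,2S,3R)-4,4-diacetyl-2-(hydroxymethyl)-3-methylcyclopentyl]acetate
Conditions: NaBH4 (0.35 equiv), EtOH/CH2Cl2, −78 °C
Reagents that add atoms: none
Why: Chemoselective hydride reduction; the aldehyde reacts far faster than the two hindered methyl ketones at low temperature, and removing it ends the risk of epimerisation at C5.

Step 5
Reactants: 9 ethyl 2-[(1S,2S,3R)-4,4-diacetyl-2-(hydroxymethyl)-3-methylcyclopentyl]acetate
Product: 11 (4aS,6R,7R,7aS)-6-acetyl-7-methylhexahydrocyclopenta[c]pyran-3(1H)-one (trans-fused keto lactone), via hydroxy keto ester 10 (not isolated)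
Conditions: NaOEt (0.3 equiv), EtOH, 0 °C → rt; AcOH; then TsOH·H2O (cat.), toluene, 80 °C
Reagents that add atoms: none
Why: Retro-Claisen cleavage: ethoxide adds to one acetyl group of the non-enolisable 1,3-diketone and expels the enolate of the remaining methyl ketone, which should equilibrate at C3 to the isomer with acetyl trans to the C4 methyl group. Acid then closes the trans-fused δ-lactone by transesterification.

Step 6
Reactants: 11 (4aS,6R,7R,7aS)-6-acetyl-7-methylhexahydrocyclopenta[c]pyran-3(1H)-one
Product: 12 (4aS,6R,7R,7aS)-7-methyl-3-oxooctahydrocyclopenta[c]pyran-6-yl acetate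
Conditions: m-CPBA, NaHCO3, CH2Cl2, rt
Reagents that add atoms: 3-chloroperoxybenzoic acid, OOC(=O)c1cccc(Cl)c1
Why: Baeyer–Villiger oxidation; the secondary ring carbon migrates in preference to methyl and with retention, so the β-acetyl group becomes the β-acetoxy group at C3. The lactone is inert to peracid.

Step 7
Reactants: 12 (4aS,6R,7R,7aS)-7-methyl-3-oxooctahydrocyclopenta[c]pyran-6-yl acetate
Product: 14 (4aS,6R,7R,7aS)-6-hydroxy-7-methylhexahydrocyclopenta[c]pyran-3(1H)-one, via dihydroxy methyl ester 13 (not isolated)
Conditions: K2CO3 (0.3 equiv), MeOH, rt; then TsOH·H2O (cat.), toluene, 80 °C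
Reagents that add atoms: none
Why: Base-catalysed methanolysis removes the acetate and opens the lactone to 13; acid-catalysed lactonisation then restores the δ-lactone. The C3 hydroxyl is trans to the C1 arm and cannot lactonise.

Step 8
Reactants: 14 (4aS,6R,7R,7aS)-6-hydroxy-7-methylhexahydrocyclopenta[c]pyran-3(1H)-one
Product: 15 (4aS,6R,7R,7aS)-6-[(benzyloxy)methoxy]-7-methylhexahydrocyclopenta[c]pyran-3(1H)-one
Conditions: BnOCH2Cl, iPr2NEt, Bu4NI (cat.), CH2Cl2, 40 °C
Reagents that add atoms: benzyl chloromethyl ether, ClCOCc1ccccc1
Why: O-Alkylation of the secondary alcohol with a chloromethyl ether under amine base gives the benzyloxymethyl acetal. It replaces the enolisable acetate before the enolate steps and is later removed together with the benzyl ether.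

Step 9
Reactants: 15 (4aS,6R,7R,7aS)-6-[(benzyloxy)methoxy]-7-methylhexahydrocyclopenta[c]pyran-3(1H)-one
Product: 17 (4S,4aR,6R,7R,7aS)-4-[(benzyloxy)methyl]-6-[(benzyloxy)methoxy]-7-methylhexahydrocyclopenta[c]pyran-3(1H)-one (benzyloxymethyl axial, cis to C2), via lithium enolate 16 (not isolated)
Conditions: LiN(iPr)2, THF, −78 °C; BnOCH2Cl, −78 °C
Reagents that add atoms: benzyl chloromethyl ether, ClCOCc1ccccc1
Why: Lactone enolate alkylation with a reactive chloromethyl ether forms the C1′–C2′ bond. In the rigid trans-fused enolate the electrophile is expected to enter along the axial direction, anti to the axial C1–H, which places the new group axial (17); any equatorial epimer formed beside it is 19 itself and is not separated.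

Step 10
Reactants: 17 (4S,4aR,6R,7R,7aS)-4-[(benzyloxy)methyl]-6-[(benzyloxy)methoxy]-7-methylhexahydrocyclopenta[c]pyran-3(1H)-one
Product: 19 (4R,4aR,6R,7R,7aS)-4-[(benzyloxy)methyl]-6-[(benzyloxy)methoxy]-7-methylhexahydrocyclopenta[c]pyran-3(1H)-one (benzyloxymethyl equatorial, trans to C2), via lithium enolate 18 (not isolated)
Conditions: LiN(iPr)2, THF, −78 → −45 °C; AcOH, −78 °C
Reagents that add atoms: none
Why: Deprotonation and kinetic protonation: both epimers give the same enolate 18, and the proton is expected to enter axially, leaving the benzyloxymethyl group equatorial, which is also the more stable arrangement. This sets C1′.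

Step 11
Reactants: 19 (4R,4aR,6R,7R,7aS)-4-[(benzyloxy)methyl]-6-[(benzyloxy)methoxy]-7-methylhexahydrocyclopenta[c]pyran-3(1H)-one
Product: 20 (2S)-3-(benzyloxy)-2-[(1R,2S,3R,4R)-4-[(benzyloxy)methoxy]-2-(hydroxymethyl)-3-methylcyclopentyl]propan-1-ol
Conditions: LiAlH4, THF, 0 °C
Reagents that add atoms: none
Why: Hydride reduction of the lactone to the diol (O-C3′ and O-C6). C1′ is no longer α to a carbonyl group and is fixed from here on; the acetal and the benzyl ether are inert.

Step 12
Reactants: 20 (2S)-3-(benzyloxy)-2-[(1R,2S,3R,4R)-4-[(benzyloxy)methoxy]-2-(hydroxymethyl)-3-methylcyclopentyl]propan-1-ol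
Product: 21 the bis(tert-butyldimethylsilyl) ether of 20 at O-C3′ and O-C6
Conditions: TBSCl, imidazole, DMF, rt
Reagents that add atoms: tert-butyldimethylsilyl chloride, CC(C)(C)[Si](C)(C)Cl
Why: Silylation of both primary alcohols; no other hydroxyl is free, so no selectivity is required.

Step 13
Reactants: 21 the bis(tert-butyldimethylsilyl) ether of 20
Product: 22 core diol with free hydroxyls at C3 and C2′ and tert-butyldimethylsilyl ethers at O-C3′ and O-C6
Conditions: H2 (1 atm), Pd(OH)2/C, EtOAc, rt
Reagents that add atoms: none
Why: Hydrogenolysis cleaves the benzyl ether and the benzyloxymethyl acetal (the hemiacetal left on O-C3 loses formaldehyde). This frees exactly the two hydroxyls that are to be acylated; silyl ethers survive in ethyl acetate.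

Step 14
Reactants: 23 (3aR,6aR)-2,2-dimethyl-3a,6a-dihydro-4H-cyclopenta[d][1,3]dioxol-4-one
Product: 24 (3aR,6aR)-2,2-dimethyltetrahydro-4H-cyclopenta[d][1,3]dioxol-4-one
Conditions: H2 (1 atm), Pd/C, EtOAc, rt
Reagents that add atoms: none
Why: Heterogeneous hydrogenation of the enone C=C; ketone and acetonide are untouched.

Step 15
Reactants: 24 (3aR,6aR)-2,2-dimethyltetrahydro-4H-cyclopenta[d][1,3]dioxol-4-one
Product: 26 methyl 2-[(3aR,5S,6aR)-2,2-dimethyl-4-oxotetrahydro-4H-cyclopenta[d][1,3]dioxol-5-yl]acetate, via lithium enolate 25 (not isolated)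
Conditions: LiN(iPr)2, THF, −78 °C; BrCH2CO2Me, DMPU, −78 → −40 °C
Reagents that add atoms: methyl bromoacetate, COC(=O)CBr
Why: Kinetic deprotonation at the CH2 group (the other α-carbon carries oxygen and would lead to β-elimination), then SN2 alkylation from the convex face of the cis-fused bicycle, anti to the dioxolane. This sets the later a3 centre (5S).

Step 16
Reactants: 26 methyl 2-[(3aR,5S,6aR)-2,2-dimethyl-4-oxotetrahydro-4H-cyclopenta[d][1,3]dioxol-5-yl]acetate
Product: 27 methyl 2-[(3aS,4E,5S,6aR)-4-ethylidene-2,2-dimethyltetrahydro-4H-cyclopenta[d][1,3]dioxol-5-yl]acetate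
Conditions: EtPPh3Br, KOtBu, THF, 0 °C → rt
Reagents that add atoms: ethyltriphenylphosphonium bromide, CC[P+](c1ccccc1)(c1ccccc1)c1ccccc1.[Br-]
Why: Wittig olefination with a non-stabilised ylide. The methyl group is expected to turn away from the oxygen-bearing ring-fusion carbon C3a, whose C–O bond lies close to the alkene plane, to give the E-alkene (methyl syn to C5), which maps onto the E-enal; geometric isomers should be separable by chromatography.

Step 17
Reactants: 27 methyl 2-[(3aS,4E,5S,6aR)-4-ethylidene-2,2-dimethyltetrahydro-4H-cyclopenta[d][1,3]dioxol-5-yl]acetate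
Product: 28 2-[(3aS,4E,5S,6aR)-4-ethylidene-2,2-dimethyltetrahydro-4H-cyclopenta[d][1,3]dioxol-5-yl]acetic acid
Conditions: LiOH, THF/H2O, rt; then 1 M HCl to pH 4, 0 °C
Reagents that add atoms: lithium hydroxide, [Li+].[OH-]
Why: Saponification of the methyl ester; acetonide and alkene are stable to base, and the stereocentre is β to the carboxyl group and cannot epimerise.

Step 18
Reactants: 22 core diol with free hydroxyls at C3 and C2′; 28 2-[(3aS,4E,5S,6aR)-4-ethylidene-2,2-dimethyltetrahydro-4H-cyclopenta[d][1,3]dioxol-5-yl]acetic acid (2.6 equiv)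
Product: 29 bis-ester of 22 with 28 at O-C3 and O-C2′
Conditions: EDC·HCl, DMAP, CH2Cl2, 0 °C → rt
Reagents that add atoms: none
Why: Steglich esterification (carbodiimide activation, acyl transfer by DMAP) of the primary and the secondary hydroxyl; the acid has no α-stereocentre, so activation cannot epimerise it.

Step 19
Reactants: 29 bis-ester of 22 with 28
Product: 30 hexol: 29 without the two acetonides and the two silyl groups
Conditions: CF3CO2H/H2O/THF, 0 °C → rt
Reagents that add atoms: none
Why: Acid-catalysed hydrolysis of the two acetonides and the two primary silyl ethers; esters survive, and a cold acidic medium is chosen because acyl migration between O-C2′ and O-C3′ is slowest there.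

Step 20
Reactants: 30 hexol
Product: 31 CNP0192766.1, the target: bis[(3S,4E)-4-formyl-3-(2-oxoethyl)hex-4-enoate] of the core at O-C3 and O-C2′ (core C1 R, C3 R, C4 R, C5 S, C1′ S)
Conditions: NaIO4, THF/H2O (pH 7 phosphate buffer), 0 °C
Reagents that add atoms: none
Why: Glycol cleavage through the cyclic periodate ester of each cis-1,2-diol; isolated hydroxyls, esters and alkenes are inert, the medium is neutral, and each enal takes its E-geometry from the exocyclic alkene.

## Compound list

1 | pentane-2,4-dione | CC(=O)CC(C)=O | starting material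
2 | allyl bromide | C=CCBr | starting material
3 | 3-allylpentane-2,4-dione | C=CCC(C(C)=O)C(C)=O | intermediate
4 | ethyl acrylate | C=CC(=O)OCC | starting material
5 | ethyl (E)-5-acetyl-6-oxohept-2-enoate | CCOC(=O)/C=C/CC(C(C)=O)C(C)=O | intermediate
6 | (E)-but-2-enal | C/C=C/C=O | starting material
7 | ethyl (2E,6R,7E)-5,5-diacetyl-8-{(2S)-2-[diphenyl(trimethylsilyloxy)methyl]pyrrolidin-1-yl}-6-methylocta-2,7-dienoate | CCOC(=O)/C=C/CC(C(C)=O)(C(C)=O)[C@H](C)/C=C/N1CCC[C@H]1C(c2ccccc2)(c3ccccc3)O[Si](C)(C)C | intermediate
8 | ethyl 2-[(1S,2S,3R)-4,4-diacetyl-2-formyl-3-methylcyclopentyl]acetate | CCOC(=O)C[C@@H]1CC(C(C)=O)(C(C)=O)[C@H](C)[C@H]1C=O | intermediate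
9 | ethyl 2-[(1S,2S,3R)-4,4-diacetyl-2-(hydroxymethyl)-3-methylcyclopentyl]acetate | CCOC(=O)C[C@@H]1CC(C(C)=O)(C(C)=O)[C@H](C)[C@H]1CO | intermediate
10 | ethyl 2-[(1S,2S,3R,4R)-4-acetyl-2-(hydroxymethyl)-3-methylcyclopentyl]acetate | CCOC(=O)C[C@@H]1C[C@@H](C(C)=O)[C@H](C)[C@H]1CO | intermediate
11 | (4aS,6R,7R,7aS)-6-acetyl-7-methylhexahydrocyclopenta[c]pyran-3(1H)-one | O=C1C[C@@H]2C[C@@H](C(C)=O)[C@H](C)[C@H]2CO1 | intermediate
12 | (4aS,6R,7R,7aS)-7-methyl-3-oxooctahydrocyclopenta[c]pyran-6-yl acetate | O=C1C[C@@H]2C[C@@H](OC(C)=O)[C@H](C)[C@H]2CO1 | intermediate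
13 | methyl 2-[(1S,2S,3R,4R)-4-hydroxy-2-(hydroxymethyl)-3-methylcyclopentyl]acetate | COC(=O)C[C@@H]1C[C@@H](O)[C@H](C)[C@H]1CO | intermediate
14 | (4aS,6R,7R,7aS)-6-hydroxy-7-methylhexahydrocyclopenta[c]pyran-3(1H)-one | O=C1C[C@@H]2C[C@@H](O)[C@H](C)[C@H]2CO1 | intermediate
15 | (4aS,6R,7R,7aS)-6-[(benzyloxy)methoxy]-7-methylhexahydrocyclopenta[c]pyran-3(1H)-one | O=C1C[C@@H]2C[C@@H](OCOCc3ccccc3)[C@H](C)[C@H]2CO1 | intermediate
16 | lithium enolate of 15 | [Li+].[O-]C1=C[C@@H]2C[C@@H](OCOCc3ccccc3)[C@H](C)[C@H]2CO1 | intermediate
17 | (4S,4aR,6R,7R,7aS)-4-[(benzyloxy)methyl]-6-[(benzyloxy)methoxy]-7-methylhexahydrocyclopenta[c]pyran-3(1H)-one | O=C1[C@H](COCc3ccccc3)[C@@H]2C[C@@H](OCOCc4ccccc4)[C@H](C)[C@H]2CO1 | intermediate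
18 | lithium enolate of 17 and 19 | [Li+].[O-]C1=C(COCc3ccccc3)[C@@H]2C[C@@H](OCOCc4ccccc4)[C@H](C)[C@H]2CO1 | intermediate
19 | (4R,4aR,6R,7R,7aS)-4-[(benzyloxy)methyl]-6-[(benzyloxy)methoxy]-7-methylhexahydrocyclopenta[c]pyran-3(1H)-one | O=C1[C@@H](COCc3ccccc3)[C@@H]2C[C@@H](OCOCc4ccccc4)[C@H](C)[C@H]2CO1 | intermediate
20 | (2S)-3-(benzyloxy)-2-[(1R,2S,3R,4R)-4-[(benzyloxy)methoxy]-2-(hydroxymethyl)-3-methylcyclopentyl]propan-1-ol | OC[C@@H](COCc1ccccc1)[C@@H]1C[C@@H](OCOCc2ccccc2)[C@H](C)[C@H]1CO | intermediate
21 | bis(tert-butyldimethylsilyl) ether of 20 at O-C3′ and O-C6 | CC(C)(C)[Si](C)(C)OC[C@@H](COCc1ccccc1)[C@@H]1C[C@@H](OCOCc2ccccc2)[C@H](C)[C@H]1CO[Si](C)(C)C(C)(C)C | intermediate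
22 | core diol, free hydroxyls at C3 and C2′, silyl ethers at O-C3′ and O-C6 | CC(C)(C)[Si](C)(C)OC[C@@H](CO)[C@@H]1C[C@@H](O)[C@H](C)[C@H]1CO[Si](C)(C)C(C)(C)C | intermediate
23 | (3aR,6aR)-2,2-dimethyl-3a,6a-dihydro-4H-cyclopenta[d][1,3]dioxol-4-one | O=C1C=C[C@H]2OC(C)(C)O[C@@H]12 | starting material
24 | (3aR,6aR)-2,2-dimethyltetrahydro-4H-cyclopenta[d][1,3]dioxol-4-one | O=C1CC[C@H]2OC(C)(C)O[C@@H]12 | intermediate
25 | lithium enolate of 24 | [Li+].[O-]C1=CC[C@H]2OC(C)(C)O[C@@H]12 | intermediate
26 | methyl 2-[(3aR,5S,6aR)-2,2-dimethyl-4-oxotetrahydro-4H-cyclopenta[d][1,3]dioxol-5-yl]acetate | O=C1[C@H](CC(=O)OC)C[C@H]2OC(C)(C)O[C@@H]12 | intermediate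
27 | methyl 2-[(3aS,4E,5S,6aR)-4-ethylidene-2,2-dimethyltetrahydro-4H-cyclopenta[d][1,3]dioxol-5-yl]acetate | C/C=C1\[C@H](CC(=O)OC)C[C@H]2OC(C)(C)O[C@@H]12 | intermediate
28 | 2-[(3aS,4E,5S,6aR)-4-ethylidene-2,2-dimethyltetrahydro-4H-cyclopenta[d][1,3]dioxol-5-yl]acetic acid | C/C=C1\[C@H](CC(=O)O)C[C@H]2OC(C)(C)O[C@@H]12 | intermediate
29 | bis-ester of 22 with 28 at O-C3 and O-C2′ | C/C=C1\[C@H](CC(=O)OC[C@H](CO[Si](C)(C)C(C)(C)C)[C@@H]3C[C@@H](OC(=O)C[C@@H]4C[C@H]5OC(C)(C)O[C@H]5/C4=C/C)[C@H](C)[C@H]3CO[Si](C)(C)C(C)(C)C)C[C@H]2OC(C)(C)O[C@@H]12 | intermediate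
30 | hexol (29 without acetonides and silyl groups) | C/C=C1\[C@H](CC(=O)OC[C@H](CO)[C@@H]3C[C@@H](OC(=O)C[C@@H]4C[C@@H](O)[C@@H](O)/C4=C/C)[C@H](C)[C@H]3CO)C[C@@H](O)[C@H]1O | intermediate
31 | CNP0192766.1 | C/C=C(/C=O)[C@@H](CC=O)CC(=O)OC[C@H](CO)[C@@H]1C[C@@H](OC(=O)C[C@H](CC=O)/C(C=O)=C\C)[C@H](C)[C@H]1CO | target

## Step count and least certain steps

Total: 20 steps. Longest linear sequence: 16 steps (steps 1–13 and 18–20). The side-chain acid 28 takes 4 steps (14–17) and is used twice.

**Step 3 (key step).**
- What may go wrong: the enol of 5 may close onto its own enoate (oxa-Michael) and so be lost as a nucleophile. The first addition may be slow because the attacking carbon is flanked by two acetyl groups, and it may revert before the ring closes. The relay of configuration to C1 in the ring closure may be incomplete.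
- Fallback: separate the two bond formations without changing them. Allyl diketone 3 and aldehyde 6 are combined under the same amine catalyst to give (3R)-4,4-diacetyl-3-methylhept-6-enal F1, in which C3 is already quaternary and cannot cyclise through oxygen. Cross-metathesis of F1 with 4 (same ruthenium catalyst as step 2) gives ethyl (2E,6R)-5,5-diacetyl-6-methyl-8-oxooct-2-enoate F2. Renewed treatment with the amine catalyst closes the ring by enamine Michael addition and comes back to 8.

**Step 10 (with step 9).**
- What may go wrong: the α-hydrogen of the axial epimer is equatorial and is removed slowly; if the temperature has to be raised, enolate 18 may lose benzyl alkoxide by β-elimination. Protonation may also be only moderately face-selective.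
- Fallback: set C1′ under thermodynamic control by a reversible conjugate addition. From 15, aminomethylation of the enolate with CH2=NMe2+ I− gives the 4-[(dimethylamino)methyl] lactone F3. Methylation with MeI gives its trimethylammonium iodide F4, and NaHCO3 eliminates this to the 4-methylene lactone F5. Benzyl alcohol with catalytic NaOBn then adds reversibly to F5, and the adduct should settle as the equatorial epimer, which is 19.

**Step 16.**
- What may go wrong: E/Z selectivity may be poor or reversed, since an α-alkoxy ketone can draw the ylide substituent to the oxygen-bearing side. The basic ylide may also epimerise C5.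
- Fallback: Horner–Wittig olefination with separable intermediates. From 26, lithiated ethyldiphenylphosphine oxide adds to the ketone to give the β-hydroxy phosphine oxide F6 as diastereomers, which are separated. The diastereomer whose stereospecific syn-elimination (NaH, DMF) gives the E-alkene is taken on and comes back to 27.

**Step 19.**
- What may go wrong: the acyl group may migrate from O-C2′ to O-C3′ across the 1,3-diol, which would invert C1′. The allylic C–O bond next to the ethylidene group may ionise under the acid that acetonide hydrolysis needs.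
- Fallback: exchange the acetonide for silyl ethers before coupling, so that the last deprotection needs only fluoride. From 27, aqueous acid gives methyl 2-[(1S,3S,4R)-2-ethylidene-3,4-dihydroxycyclopentyl]acetate F7 (E-alkene). Et3SiOTf/2,6-lutidine gives its bis(triethylsilyl) ether F8, and LiOH gives the acid F9. Esterification of 22 with F9 as in step 18 gives the hexasilyl bis-ester F10, and HF·pyridine in THF removes all six silyl groups and comes back to 30.

## Further compounds

F1 | step 3 | (3R)-4,4-diacetyl-3-methylhept-6-enal | C=CCC(C(C)=O)(C(C)=O)[C@H](C)CC=O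
F2 | step 3 | ethyl (2E,6R)-5,5-diacetyl-6-methyl-8-oxooct-2-enoate | CCOC(=O)/C=C/CC(C(C)=O)(C(C)=O)[C@H](C)CC=O
F3 | step 10 | (4aR,6R,7R,7aS)-6-[(benzyloxy)methoxy]-4-[(dimethylamino)methyl]-7-methylhexahydrocyclopenta[c]pyran-3(1H)-one (C4 epimers) | CN(C)CC1[C@@H]2C[C@@H](OCOCc3ccccc3)[C@H](C)[C@H]2COC1=O
F4 | step 10 | trimethylammonium iodide of F3 | C[N+](C)(C)CC1[C@@H]2C[C@@H](OCOCc3ccccc3)[C@H](C)[C@H]2COC1=O.[I-]
F5 | step 10 | (4aR,6R,7R,7aS)-6-[(benzyloxy)methoxy]-7-methyl-4-methylidenehexahydrocyclopenta[c]pyran-3(1H)-one | C=C1[C@@H]2C[C@@H](OCOCc3ccccc3)[C@H](C)[C@H]2COC1=O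
F6 | step 16 | methyl 2-[(3aR,5S,6aR)-4-[1-(diphenylphosphoryl)ethyl]-4-hydroxy-2,2-dimethyltetrahydro-4H-cyclopenta[d][1,3]dioxol-5-yl]acetate (diastereomers at the two new centres) | OC1(C(C)P(=O)(c3ccccc3)c4ccccc4)[C@H](CC(=O)OC)C[C@H]2OC(C)(C)O[C@@H]12
F7 | step 19 | methyl 2-[(1S,2E,3S,4R)-2-ethylidene-3,4-dihydroxycyclopentyl]acetate | C/C=C1\[C@H](CC(=O)OC)C[C@@H](O)[C@H]1O
F8 | step 19 | bis(triethylsilyl) ether of F7 | C/C=C1\[C@H](CC(=O)OC)C[C@@H](O[Si](CC)(CC)CC)[C@H]1O[Si](CC)(CC)CC
F9 | step 19 | 2-[(1S,2E,3S,4R)-2-ethylidene-3,4-bis(triethylsilyloxy)cyclopentyl]acetic acid | C/C=C1\[C@H](CC(=O)O)C[C@@H](O[Si](CC)(CC)CC)[C@H]1O[Si](CC)(CC)CC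
F10 | step 19 | bis-ester of 22 with F9 at O-C3 and O-C2′ | C/C=C1\[C@H](CC(=O)OC[C@H](CO[Si](C)(C)C(C)(C)C)[C@@H]3C[C@@H](OC(=O)C[C@@H]4C[C@@H](O[Si](CC)(CC)CC)[C@@H](O[Si](CC)(CC)CC)/C4=C/C)[C@H](C)[C@H]3CO[Si](C)(C)C(C)(C)C)C[C@@H](O[Si](CC)(CC)CC)[C@H]1O[Si](CC)(CC)CC
A1 | alternative 1 | 3-ethoxy-7-methyl-6-(4-methoxybenzyloxy)-4-[(4-methoxybenzyloxy)methyl]-3,4,4a,5,6,7-hexahydrocyclopenta[c]pyran, endo adduct | COc1ccc(cc1)COC[C@H]2[C@@H]3C[C@@H](OCc4ccc(OC)cc4)[C@H](C)C3=CO[C@@H]2OCC
A2 | alternative 1 | trans-4-(4-methoxybenzyloxy)-5-methylcyclopent-1-ene-1-carbaldehyde | O=CC1=CC[C@@H](OCc2ccc(OC)cc2)[C@@H]1C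
A3 | alternative 1 | (E)-1-ethoxy-3-(4-methoxybenzyloxy)prop-1-ene | CCO/C=C/COCc1ccc(OC)cc1
A4 | alternative 2 | trans,trans-4-(2,2-dimethyl-1,3-dioxan-5-yl)-2-methyl-3-vinylcyclopentan-1-one | CC1(C)OCC(CO1)[C@@H]2CC(=O)[C@H](C)[C@H]2C=C
A5 | alternative 2 | 4-(2,2-dimethyl-1,3-dioxan-5-yl)cyclopent-2-en-1-one | CC1(C)OCC(CO1)[C@@H]2CC(=O)C=C2
A6 | alternative 3 | fully protected bis-adduct with both side chains in place | C/C=C(/CO[Si](C)(C)C(C)(C)C)[C@@H](CC(OC)OC)CC(=O)OC[C@H](CO[Si](C)(C)C(C)(C)C)[C@@H]1C[C@@H](OC(=O)C[C@H](CC(OC)OC)/C(CO[Si](C)(C)C(C)(C)C)=C\C)[C@H](C)[C@H]1CO[Si](C)(C)C(C)(C)C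
A7 | alternative 3 | bis[(E)-5,5-dimethoxypent-2-enoate] of core diol 22 | COC(OC)C/C=C/C(=O)OC[C@H](CO[Si](C)(C)C(C)(C)C)[C@@H]1C[C@@H](OC(=O)/C=C/CC(OC)OC)[C@H](C)[C@H]1CO[Si](C)(C)C(C)(C)C
A8 | alternative 3 | (E)-[1-(tert-butyldimethylsilyloxy)but-2-en-2-yl]boronic acid | C/C=C(/CO[Si](C)(C)C(C)(C)C)B(O)O
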